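The eight-membered carbocycle and its bridging β-keto-γ-lactone are unveiled last, by hydroxylating C3 of a bicyclo[3.3.1]nonane-2,4,9-trione and letting the new alkoxide cleave the C1–C9 bond (retro-Claisen). Everything rests on making that bicycle by closing ring B through the C5–C6 bond: the C5 enolate of a preformed, non-aromatisable cyclohexane-1,3,5-trione (ring A, C3 blocked by an ester) displaces a primary halide at C6 of the chiral side chain held on C1. The step exploits the 1,3-placement of C1 and C5 across the C9 carbonyl (the later lactone carbonyl) and the acidity of the triketone C5–H; the chain stereocentres C7 and C8 dictate both bridgeheads.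

Key step: step 11

Locants: C1–C9 are the bicyclo[3.3.1]nonane locants of 17 and are kept for the target (C1 = benzoyl-bearing CH, C3 = O-bearing lactone carbon, C5 = lactone α-carbon, C6 = ring CH2 next to it, C9 = lactone carbonyl); ring A = C1–C2–C3–C4–C5–C9, ring B = C1–C9–C5–C6–C7–C8.
Assumption 1: the C1 methine of the target lies between two ketones and is configurationally labile, so the required configuration is taken to be the thermodynamically preferred one.
Assumption 2: the (R,R) boron controller with i-Pr2NEt in CH2Cl2 is taken to give the Z(O) boron enolate and the (2R,3S) acid; if the sense of induction is the opposite, the (S,S) controller is used.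

Step 1
Reactants: 1 geraniol; 2 5-methylhex-4-enoic acid
Product: 3 (2E)-3,7-dimethylocta-2,6-dien-1-yl 5-methylhex-4-enoate
Conditions: DCC, DMAP (cat.), CH2Cl2, 0 °C → rt
Reagents that add atoms: none
Why: Steglich esterification of the primary allylic alcohol with the unhindered acid forms the Claisen substrate without touching the trisubstituted olefins.

Step 2
Reactants: 3 geranyl ester
Product: 5 (2R,3S)-3-ethenyl-3,7-dimethyl-2-(3-methylbut-2-en-1-yl)oct-6-enoic acid, via boron ketene acetal 4 (not isolated)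
Conditions: (R,R)-2-bromo-1,3-bis[3,5-bis(trifluoromethyl)phenylsulfonyl]-4,5-diphenyl-1,3,2-diazaborolidine (1.1 equiv), i-Pr2NEt, CH2Cl2, −78 °C → 4 °C; aqueous work-up
Reagents that add atoms: none
Why: Enantioselective Ireland–Claisen rearrangement: the Z(O) boron ketene acetal 4 rearranges through a chair in which the (E)-olefin places homoprenyl equatorial and methyl axial on the future C8 and the enolate places prenyl equatorial on the future C7, which gives the 2,3-unlike acid, while the C2-symmetric sulfonamide ligand on boron selects the enantiotopic face.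

Step 3
Reactants: 5 acid
Product: 6 (2R,3S)-3-ethenyl-3,7-dimethyl-2-(3-methylbut-2-en-1-yl)oct-6-en-1-ol
Conditions: LiAlH4, THF, 0 °C → rt
Reagents that add atoms: none
Why: Hydride reduction of the carboxylic acid with LiAlH4 gives the primary alcohol (future C6) and leaves the isolated olefins and both stereocentres unchanged.

Step 4
Reactants: 6 alcohol
Product: 7 (6S,7R)-7-(chloromethyl)-6-ethenyl-2,6,10-trimethylundeca-2,9-diene
Conditions: PPh3, CCl4, CH2Cl2, reflux
Reagents that add atoms: carbon tetrachloride ClC(Cl)(Cl)Cl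
Why: Appel chlorination at the primary carbon installs a leaving group on C6 that survives the later enolate steps, because a β-branched primary chloride is a slow electrophile until it is exchanged for iodide.

Step 5
Reactants: 7 chloride
Product: 8 (3S,4R)-4-(chloromethyl)-3,7-dimethyl-3-(4-methylpent-3-en-1-yl)oct-6-enal
Conditions: PdCl2(PhCN)2 (cat.), CuCl2·2H2O (cat.), AgNO2 (cat.), t-BuOH/MeNO2, O2 (1 atm), rt
Reagents that add atoms: dioxygen O=O
Why: Aldehyde-selective (anti-Markovnikov) Wacker oxidation under nitrite co-catalysis is known for vinyl groups on quaternary carbons, so the vinyl unit becomes C1H2–C9HO while the trisubstituted olefins and the alkyl chloride are not oxidised.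

Step 6
Reactants: 9 dimethyl malonate
Product: 10 dimethyl 2-(3-methylbut-2-en-1-yl)malonate
Conditions: NaH, THF, 0 °C → rt (malonate in excess)
Reagents that add atoms: 1-bromo-3-methylbut-2-ene (prenyl bromide) CC(C)=CCBr
Why: Malonic ester alkylation with the primary allylic bromide, run with excess malonate to suppress dialkylation, gives the unit that supplies C2, C3 and the temporary ester.

Step 7
Reactants: 10 prenylmalonate; 2 5-methylhex-4-enoic acid
Product: 12 dimethyl 2-(5-methylhex-4-enoyl)-2-(3-methylbut-2-en-1-yl)malonate, via acid chloride 11 (not isolated)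
Conditions: 2, (COCl)2, DMF (cat.), CH2Cl2, rt; then sodium enolate of 10 (NaH, THF), 0 °C → rt
Reagents that add atoms: none
Why: C-acylation of the sodium enolate of the substituted malonate by acid chloride 11 gives a non-enolisable acylmalonate whose only acidic CH2 is the future C5.

Step 8
Reactants: 12 acylmalonate; 8 aldehyde
Product: 13 dimethyl 2-[(5S,6R)-6-(chloromethyl)-3-hydroxy-5,9-dimethyl-5-(4-methylpent-3-en-1-yl)-2-(3-methylbut-2-en-1-yl)dec-8-enoyl]-2-(3-methylbut-2-en-1-yl)malonate (diastereomer mixture at C2 and C3 of the acyl chain)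
Conditions: LiN(i-Pr)2, THF, −78 °C; then 8; AcOH quench at −78 °C
Reagents that add atoms: none
Why: Directed aldol addition of the single possible lithium enolate of 12 to aldehyde 8 at −78 °C forms the C5–C9 bond, and the two new stereocentres need no control because the next steps make them trigonal or epimerisable.

Step 9
Reactants: 13 aldol adduct
Product: 14 dimethyl 2-[(5S,6R)-6-(chloromethyl)-5,9-dimethyl-5-(4-methylpent-3-en-1-yl)-2-(3-methylbut-2-en-1-yl)-3-oxodec-8-enoyl]-2-(3-methylbut-2-en-1-yl)malonate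
Conditions: Dess–Martin periodinane, CH2Cl2, 0 °C → rt
Reagents that add atoms: none
Why: Dess–Martin oxidation converts the β-hydroxy ketone into the 1,3-diketone under neutral conditions that spare the olefins and the chloride.

Step 10
Reactants: 14 triketo diester
Product: 15 methyl 5-[(6S,7R)-7-(chloromethyl)-2,6,10-trimethylundeca-2,9-dien-6-yl]-1,3-bis(3-methylbut-2-en-1-yl)-2,4,6-trioxocyclohexane-1-carboxylate (enolised; mixture at the ring stereocentres)
Conditions: LiN(i-Pr)2 (2.3 equiv), THF, −78 → 0 °C; dilute HCl work-up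
Reagents that add atoms: none
Why: Dieckmann condensation of the diketone dianion, whose terminal carbanion C1 attacks one of the two malonate esters in a 6-exo-trig closure, builds ring A and is driven by double deprotonation of the product, while the quaternary C3 prevents aromatisation to a phloroglucinol and the alkyl chloride is too slow to react at or below 0 °C.

Step 11
Reactants: 15 chloro trione
Product: 17 methyl (1R,5S,7S,8R)-8-methyl-8-(4-methylpent-3-en-1-yl)-3,5,7-tris(3-methylbut-2-en-1-yl)-2,4,9-trioxobicyclo[3.3.1]nonane-3-carboxylate (C3 epimer mixture), via iodo trione 16 (not isolated)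
Conditions: LiN(SiMe3)2 (1.05 equiv), LiI (3 equiv), THF/toluene, 0 → 70 °C
Reagents that add atoms: none
Why: Finkelstein exchange gives iodide 16, and the lithium enolate at C5 of ring A (conjugated with the C4 and C9 carbonyls) then displaces iodide at C6 in an intramolecular enolate C-alkylation of the kind used for alkylative dearomatisation of acylphloroglucinols, closing ring B and the bicyclo[3.3.1]nonane. Ring B closes in a 6-(enolendo)-exo-tet mode through a chair in which the C7 prenyl and C8 homoprenyl groups are equatorial and the C8 methyl is axial. C5 can only be bonded on the face of ring A that carries the side chain, so its configuration is tied to C1 through the one-carbon C9 bridge, and C1 itself is an epimerisable 1,3-diketone methine that is funnelled into the reactive epimer with the tertiary-alkyl chain axial. The chair preference of ring B therefore sets both bridgeheads relative to C7 and C8. The step needs C- over O-alkylation and C5 over C3 attack: C3 is quaternary, allylic 1,3-strain keeps the bulky chain axial on C1 so that C6 sits over C5 and away from the in-plane enolate oxygens, and lithium counter-ions in a weakly polar medium with a soft iodide leaving group favour the carbon terminus.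

Step 12
Reactants: 17 bicyclic ester
Product: 18 methyl (1S,5S,7S,8R)-1-benzoyl-8-methyl-8-(4-methylpent-3-en-1-yl)-3,5,7-tris(3-methylbut-2-en-1-yl)-2,4,9-trioxobicyclo[3.3.1]nonane-3-carboxylate (C3 epimer mixture)
Conditions: lithium 2,2,6,6-tetramethylpiperidide (from the amine and n-BuLi), THF, −78 °C; then PhCOCl
Reagents that add atoms: benzoyl chloride O=C(Cl)c1ccccc1
Why: Bridgehead deprotonation at C1, the only acidic C–H left in the non-enolisable trione, and C-acylation of the configurationally fixed bridgehead carbanion with benzoyl chloride follow the established bridgehead acylation of bicyclo[3.3.1]nonane-2,4,9-triones and retain the C1 configuration.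

Step 13
Reactants: 18 benzoyl bicyclic ester
Product: 19 (1R,5R,7S,8R)-1-benzoyl-4-hydroxy-8-methyl-8-(4-methylpent-3-en-1-yl)-3,5,7-tris(3-methylbut-2-en-1-yl)bicyclo[3.3.1]non-3-ene-2,9-dione
Conditions: LiCl, H2O (2 equiv), DMSO, 120 °C; dilute HCl work-up
Reagents that add atoms: none
Why: Krapcho dealkoxycarbonylation (chloride attack on the methyl group, then loss of CO2 from the carboxylate flanked by two ketones) removes the blocking ester and gives the enolised β-diketone, so the C3 stereocentre of the mixture disappears.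

Step 14
Reactants: 19 enolised trione
Product: 21 target CNP0269674.1, via 3-hydroxy trione 20 (not isolated)
Conditions: KN(SiMe3)2, THF, −78 °C; 2-(phenylsulfonyl)-3-phenyloxaziridine, −78 → 0 °C; aq. NH4Cl; then Et3N (cat.), CH2Cl2, rt
Reagents that add atoms: 2-(phenylsulfonyl)-3-phenyloxaziridine O=S(=O)(N1OC1c1ccccc1)c1ccccc1
Why: Enolate hydroxylation with the N-sulfonyloxaziridine occurs at C3 on the face syn to the C9 carbonyl and anti to the C6–C7–C8 bridge, and the resulting alkoxide 20 adds to C9 and cleaves C1–C9 by a retro-Claisen fragmentation that expels the doubly stabilised C1 enolate, so the lactone bridge fixes C3 relative to C5 and the labile C1 centre is equilibrated to the target configuration (Assumption 1).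

Compound list
1 | geraniol, (2E)-3,7-dimethylocta-2,6-dien-1-ol | CC(C)=CCC/C(C)=C/CO | starting material
2 | 5-methylhex-4-enoic acid | CC(C)=CCCC(=O)O | starting material
3 | (2E)-3,7-dimethylocta-2,6-dien-1-yl 5-methylhex-4-enoate | CC(C)=CCC/C(C)=C/COC(=O)CCC=C(C)C | intermediate
4 | Z(O) boron ketene acetal of 3 (alkyl cis to O–B) on the (4R,5R)-1,3-bis[3,5-bis(trifluoromethyl)phenylsulfonyl]-4,5-diphenyl-1,3,2-diazaborolidine | CC(C)=CC/C=C(\OB1N(S(=O)(=O)c2cc(cc(c2)C(F)(F)F)C(F)(F)F)[C@H](c2ccccc2)[C@@H](c2ccccc2)N1S(=O)(=O)c1cc(cc(c1)C(F)(F)F)C(F)(F)F)OC/C=C(\C)CCC=C(C)C | intermediate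
5 | (2R,3S)-3-ethenyl-3,7-dimethyl-2-(3-methylbut-2-en-1-yl)oct-6-enoic acid | CC(C)=CCC[C@@](C)(C=C)[C@@H](CC=C(C)C)C(=O)O | intermediate
6 | (2R,3S)-3-ethenyl-3,7-dimethyl-2-(3-methylbut-2-en-1-yl)oct-6-en-1-ol | CC(C)=CCC[C@@](C)(C=C)[C@@H](CC=C(C)C)CO | intermediate
7 | (6S,7R)-7-(chloromethyl)-6-ethenyl-2,6,10-trimethylundeca-2,9-diene | CC(C)=CCC[C@@](C)(C=C)[C@@H](CC=C(C)C)CCl | intermediate
8 | (3S,4R)-4-(chloromethyl)-3,7-dimethyl-3-(4-methylpent-3-en-1-yl)oct-6-enal | CC(C)=CCC[C@@](C)(CC=O)[C@@H](CC=C(C)C)CCl | intermediate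
9 | dimethyl malonate | COC(=O)CC(=O)OC | starting material
10 | dimethyl 2-(3-methylbut-2-en-1-yl)malonate | COC(=O)C(CC=C(C)C)C(=O)OC | intermediate
11 | 5-methylhex-4-enoyl chloride | CC(C)=CCCC(Cl)=O | intermediate
12 | dimethyl 2-(5-methylhex-4-enoyl)-2-(3-methylbut-2-en-1-yl)malonate | COC(=O)C(CC=C(C)C)(C(=O)OC)C(=O)CCC=C(C)C | intermediate
13 | dimethyl 2-[(5S,6R)-6-(chloromethyl)-3-hydroxy-5,9-dimethyl-5-(4-methylpent-3-en-1-yl)-2-(3-methylbut-2-en-1-yl)dec-8-enoyl]-2-(3-methylbut-2-en-1-yl)malonate (mixture at C2 and C3 of the acyl chain) | COC(=O)C(CC=C(C)C)(C(=O)OC)C(=O)C(CC=C(C)C)C(O)C[C@](C)(CCC=C(C)C)[C@@H](CC=C(C)C)CCl | intermediate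
14 | dimethyl 2-[(5S,6R)-6-(chloromethyl)-5,9-dimethyl-5-(4-methylpent-3-en-1-yl)-2-(3-methylbut-2-en-1-yl)-3-oxodec-8-enoyl]-2-(3-methylbut-2-en-1-yl)malonate | COC(=O)C(CC=C(C)C)(C(=O)OC)C(=O)C(CC=C(C)C)C(=O)C[C@](C)(CCC=C(C)C)[C@@H](CC=C(C)C)CCl | intermediate
15 | methyl 5-[(6S,7R)-7-(chloromethyl)-2,6,10-trimethylundeca-2,9-dien-6-yl]-1,3-bis(3-methylbut-2-en-1-yl)-2,4,6-trioxocyclohexane-1-carboxylate (keto form drawn; ring stereocentres unassigned) | COC(=O)C1(CC=C(C)C)C(=O)C(CC=C(C)C)C(=O)C(C1=O)[C@](C)(CCC=C(C)C)[C@@H](CC=C(C)C)CCl | intermediate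
16 | methyl 5-[(6S,7R)-7-(iodomethyl)-2,6,10-trimethylundeca-2,9-dien-6-yl]-1,3-bis(3-methylbut-2-en-1-yl)-2,4,6-trioxocyclohexane-1-carboxylate | COC(=O)C1(CC=C(C)C)C(=O)C(CC=C(C)C)C(=O)C(C1=O)[C@](C)(CCC=C(C)C)[C@@H](CC=C(C)C)CI | intermediate
17 | methyl (1R,5S,7S,8R)-8-methyl-8-(4-methylpent-3-en-1-yl)-3,5,7-tris(3-methylbut-2-en-1-yl)-2,4,9-trioxobicyclo[3.3.1]nonane-3-carboxylate (C3 epimers) | CC(C)=CCC[C@]1(C)[C@@H](CC=C(C)C)C[C@]2(CC=C(C)C)C(=O)C(CC=C(C)C)(C(=O)OC)C(=O)[C@H]1C2=O | intermediate
18 | methyl (1S,5S,7S,8R)-1-benzoyl-8-methyl-8-(4-methylpent-3-en-1-yl)-3,5,7-tris(3-methylbut-2-en-1-yl)-2,4,9-trioxobicyclo[3.3.1]nonane-3-carboxylate (C3 epimers) | CC(C)=CCC[C@]1(C)[C@@H](CC=C(C)C)C[C@]2(CC=C(C)C)C(=O)C(CC=C(C)C)(C(=O)OC)C(=O)[C@@]1(C(=O)c1ccccc1)C2=O | intermediate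
19 | (1R,5R,7S,8R)-1-benzoyl-4-hydroxy-8-methyl-8-(4-methylpent-3-en-1-yl)-3,5,7-tris(3-methylbut-2-en-1-yl)bicyclo[3.3.1]non-3-ene-2,9-dione | CC(C)=CCC[C@]1(C)[C@@H](CC=C(C)C)C[C@]2(CC=C(C)C)C(O)=C(CC=C(C)C)C(=O)[C@@]1(C(=O)c1ccccc1)C2=O | intermediate
20 | (1S,3R,5S,7S,8R)-1-benzoyl-3-hydroxy-8-methyl-8-(4-methylpent-3-en-1-yl)-3,5,7-tris(3-methylbut-2-en-1-yl)bicyclo[3.3.1]nonane-2,4,9-trione | CC(C)=CCC[C@]1(C)[C@@H](CC=C(C)C)C[C@]2(CC=C(C)C)C(=O)[C@](O)(CC=C(C)C)C(=O)[C@@]1(C(=O)c1ccccc1)C2=O | intermediate
21 | CNP0269674.1, (1R,3S,4R,5R,7S)-5-benzoyl-4-methyl-4-(4-methylpent-3-en-1-yl)-1,3,7-tris(3-methylbut-2-en-1-yl)-8-oxabicyclo[5.2.1]decane-6,9,10-trione | CC(C)=CCC[C@]1(C)[C@@H](CC=C(C)C)C[C@@]2(CC=C(C)C)C(=O)O[C@@](CC=C(C)C)(C(=O)[C@H]1C(=O)c1ccccc1)C2=O | target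

Total step count: 14. Longest linear sequence: 12 steps (1–5, then 8–14, from geraniol); steps 6 and 7 make the side fragment 12.

Steps most likely to fail

Step 11. The risk is O-alkylation through the enolate oxygen on C9 (or C2), which would give a fused dihydropyran instead of the bridged carbocycle; substitution at the β-branched carbon may also be slow enough for the trione to decompose. The fallback sets out from 15 and returns at 17, replacing the irreversible displacement by a reversible, carbon-selective aldol closure. The O-cyclised enol ether F1 (formed cleanly from 15 with K2CO3/NaI in DMF) is hydrolysed with dilute HCl in aqueous THF to the hydroxy trione F2. Oxidation with TEMPO (cat.)/PhI(OAc)2 gives the aldehyde F3, which under piperidinium acetate closes by intramolecular aldol addition of C5 to the C6 aldehyde to the 6-hydroxy bicycle F4. Acylation with phenyl chlorothionoformate (pyridine, DMAP) gives the thiocarbonate F5, and Barton–McCombie reduction (Bu3SnH at high concentration, AIBN, toluene, 80 °C) returns 17.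

Step 12. The risk is that the hindered bridgehead carbanion next to the quaternary C8 is acylated too slowly, so that proton return or ring-opening of the non-enolisable triketone by the base competes. The fallback sets out from 17 and returns at 18, separating the deprotonation from the C–C bond formation. The bridgehead anion is quenched with the small, fast electrophile I2 to give the bridgehead iodide F6; iodine–magnesium exchange (i-PrMgCl·LiCl, −78 °C) and addition to benzaldehyde give the carbinol F7; Dess–Martin oxidation gives 18.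

Step 14. The risks are poor facial selectivity in the oxidation at C3, oxidation of the prenyl olefins, and attack of the C3 alkoxide on the benzoyl carbonyl instead of C9. The fallback sets out from 19 and returns at 21, separating the oxidation from the fragmentation. Acetoxylation of the enolised diketone with PhI(OAc)2 gives the 3-acetoxy trione F8, whose correct C3 epimer is purified; mild methanolysis (K2CO3, MeOH, 0 °C) then releases the C3 alkoxide, which undergoes the same retro-Claisen lactonisation to 21.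

Further compounds
F1 | step 11 | O-cyclised enol ether of 15: methyl (3R,4R)-4-methyl-4-(4-methylpent-3-en-1-yl)-3,6,8-tris(3-methylbut-2-en-1-yl)-5,7-dioxo-3,4,4a,5,6,7-hexahydro-2H-chromene-6-carboxylate | COC(=O)C1(CC=C(C)C)C(=O)C(CC=C(C)C)=C2OC[C@H](CC=C(C)C)[C@@](C)(CCC=C(C)C)C2C1=O
F2 | step 11 | hydroxy trione (15 with CH2OH in place of CH2Cl) | COC(=O)C1(CC=C(C)C)C(=O)C(CC=C(C)C)C(=O)C(C1=O)[C@](C)(CCC=C(C)C)[C@@H](CC=C(C)C)CO
F3 | step 11 | aldehyde trione (15 with CHO in place of CH2Cl) | COC(=O)C1(CC=C(C)C)C(=O)C(CC=C(C)C)C(=O)C(C1=O)[C@](C)(CCC=C(C)C)[C@@H](CC=C(C)C)C=O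
F4 | step 11 | 6-hydroxy derivative of 17 (carbinol epimers) | CC(C)=CCC[C@]1(C)[C@@H](CC=C(C)C)C(O)[C@]2(CC=C(C)C)C(=O)C(CC=C(C)C)(C(=O)OC)C(=O)[C@H]1C2=O
F5 | step 11 | 6-O-(phenoxythiocarbonyl) derivative of F4 | CC(C)=CCC[C@]1(C)[C@@H](CC=C(C)C)C(OC(=S)Oc3ccccc3)[C@]2(CC=C(C)C)C(=O)C(CC=C(C)C)(C(=O)OC)C(=O)[C@H]1C2=O
F6 | step 12 | 1-iodo derivative of 17 (bridgehead iodide) | CC(C)=CCC[C@]1(C)[C@@H](CC=C(C)C)C[C@]2(CC=C(C)C)C(=O)C(CC=C(C)C)(C(=O)OC)C(=O)[C@@]1(I)C2=O
F7 | step 12 | 1-[hydroxy(phenyl)methyl] derivative of 17 (carbinol epimers) | CC(C)=CCC[C@]1(C)[C@@H](CC=C(C)C)C[C@]2(CC=C(C)C)C(=O)C(CC=C(C)C)(C(=O)OC)C(=O)[C@@]1(C(O)c1ccccc1)C2=O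
F8 | step 14 | 3-acetoxy trione (O-acetate of 20) | CC(C)=CCC[C@]1(C)[C@@H](CC=C(C)C)C[C@]2(CC=C(C)C)C(=O)[C@](OC(C)=O)(CC=C(C)C)C(=O)[C@@]1(C(=O)c1ccccc1)C2=O
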